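3 questions stand on this flask, two orders and one yield, and our own reckoning goes to the yield.

| flask | starting material | coupling partner | target | time |
|---|---|---|---|---|
| red | 0.500 M | 1.00 M |  |  |
| amber | 0.250 M | 0.750 M |  |  |
| violet | 0.500 M | 1.00 M | 0.250 M |  |
| blue | 0.250 M | 1.00 M |  |  |
| teal | 0.170 M | 0.500 M |  | 60 min |

| run | time / min | [target] / M |
|---|---|---|
| red run | 10 | 0.025 |
| red run | 20 | 0.057 |
| red run | 30 | 0.067 |
| red run | 40 | 0.096 |
| red run | 50 | 0.098 |
| red run | 60 | 0.104 |
| amber run | 10 | 0.016 |
| amber run | 20 | 0.028 |
| amber run | 30 | 0.033 |
| amber run | 40 | 0.046 |
| amber run | 50 | 0.046 |
| amber run | 60 | 0.040 |
| violet run | 10 | 0.250 |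
| violet run | 20 | 0.260 |
| violet run | 30 | 0.254 |
| violet run | 40 | 0.249 |
| violet run | 50 | 0.231 |
| violet run | 60 | 0.231 |
| blue run | 10 | 0.024 |
| blue run | 20 | 0.030 |
| blue run | 30 | 0.031 |
| blue run | 40 | 0.041 |
| blue run | 50 | 0.056 |
| blue run | 60 | 0.062 |

(scatter of a reading: 0.007 M)

- how the opening rate goes with [starting material] round the charge of the red run: the exponent of the rate at two percent of starting material gone to target (one fixed amount of target, the same in the runs compared)
- how the opening rate goes with [coupling partner] round the charge of the red run: the exponent of the rate at two percent of starting material gone to target
- target in the teal run at 60 min, as a share of the starting material charged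

- Overall: starting material + coupling partner -> target.
- Constant volume, constant temperature.
- An order is taken over about fifteen percent of the charge, up and down.

The red and amber curves flatten late in the run, and the violet run lets us read what becomes of target once it is made. Violet and red differ by the added target, so if that addition leaves the making undisturbed, their difference is what remains of it. At 60 min that difference is 0.127 M, half of the 0.250 M added. Read as a first-order loss, this gives 0.0113 /min.

Now we integrate. If each unit of starting material charged makes target at a steady fraction a per minute, while target is lost at that constant, the share at time t is a(1 − exp(−kt))/k, with k the loss constant. At 60 min this bracket is the surviving time, the stretch of loss-free making that leaves the same target, 43.6 min.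

Dividing the final shares by it gives a: 0.00477 /min for red, 0.00569 /min for blue and 0.00367 /min for amber. Their mean, times the surviving time, puts the teal run near 20.5%.

The weak link is amber, whose ratio of coupling partner to starting material, 3.00, lies close to teal's 2.94. Its last reading is lower than the one before it, by less than the scatter of 0.007 M. So we average amber's last 3 readings, centred on 50 min, where the surviving time is 38.2 min. That gives 0.00461 /min, and we commit to 20.1% for teal.

The forecast says 0.9 and 0.8 for the orders and 11.5% for teal, “Treating these as equilibria”. Our teal figure is higher than its value, by 8.6 percentage points.

The flask gives orders of 0.77 and 0.33, and 20.6% for teal.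

    starting material + coupling partner → intermediate (0.2340 /M/min)
    intermediate → target (0.02178 /min)
    target → decomposed product (0.01170 /min)
    2 coupling partner → lost reagent (0.5586 /M/min)

Where the same amount of target has been made, the rate measured against that of the red run is 0.56 in the blue run, which was charged with half the starting material of the red run. Teal's share divided by the surviving time is 0.00472 /min. The blue run's rate at that point, 0.0016 M/min, held for the surviving time, gives 0.0698 M, and its reading at 60 min is 0.062 M.

The data are simulated with made-up constants, and the scatter is random.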